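**Plan**

- Retrosynthesis: first remove C2 of the pyranone (cuts O1–C2 and C2–C3), which leaves a 2-hydroxydeoxybenzoin; then open ring A at C5–C6 and C4a–C8a.
- Enabling feature: ring A carries O on C8a, prenyl on C8, OH on C7, OMe on C6, H on C5 and the acyl carbon on C4a. This is the pattern of a 1,4-dimethoxy-1,3-bis(silyloxy)-2-prenylbutadiene (C8a–C8–C7–C6) joined to a terminal ynone (C5, C4a).
- Further cuts: C8–CH2 of the prenyl group (β-keto ester alkylation) and C4–C4a (Weinreb amide plus ethynyl Grignard reagent).
- Forward order: ring B is bought as homoveratric acid, ring A is built by diene–ynone benzannulation, and ring C (the pyranone) is closed last with a one-carbon unit.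
- Stereochemistry: the target has no stereocentre and no stereogenic alkene; only the 3Z geometry of the diene (methoxy group pointing outwards) matters, and only for reactivity.

Key step: step 6

Assumption: since the target is achiral, "single enantiomer" is taken to mean the single constitution drawn; there is no configuration to control.

**Step 1**
Reactants: 1 methyl 4-methoxy-3-oxobutanoate; 2 prenyl bromide (1-bromo-3-methylbut-2-ene)
Product: 3 methyl 4-methoxy-2-(3-methylbut-2-en-1-yl)-3-oxobutanoate (racemic, C2 labile)
Conditions: NaH (1.0 equiv), THF, 0 °C; then 2 (0.95 equiv), 0 → 20 °C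
Reagents that add atoms: none
Why: The C2–H between ketone and ester is the only acidic site for one equivalent of base, and the sodium enolate should undergo SN2 C-alkylation with the allylic bromide (β-keto ester alkylation), a slight excess of 1 suppressing dialkylation.

**Step 2**
Reactants: 3 methyl 4-methoxy-2-(3-methylbut-2-en-1-yl)-3-oxobutanoate
Product: 4 methyl 4-methoxy-2-(3-methylbut-2-en-1-yl)-3-(trimethylsilyloxy)but-2-enoate (E/Z mixture)
Conditions: TMSCl, Et3N, PhMe, 20 °C; filtration, distillation
Reagents that add atoms: chlorotrimethylsilane, C[Si](C)(C)Cl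
Why: Amine-mediated O-silylation of the enolised β-keto ester should give the conjugated β-silyloxy enoate (first stage of the Chan-type bis(silyl enol ether) synthesis), and its alkene geometry is irrelevant because that bond becomes the central single bond of the diene.

**Step 3**
Reactants: 4 methyl 4-methoxy-2-(3-methylbut-2-en-1-yl)-3-(trimethylsilyloxy)but-2-enoate
Product: 5 (3Z)-1,4-dimethoxy-2-(3-methylbut-2-en-1-yl)-1,3-bis(trimethylsilyloxy)buta-1,3-diene
Conditions: LDA, THF, −78 °C; then TMSCl, −78 → 20 °C; salts removed under Ar, used crude
Reagents that add atoms: chlorotrimethylsilane, C[Si](C)(C)Cl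
Why: LDA should remove the γ-hydrogen at C4 (vinylogous to the ester and further acidified by the methoxy group) and the extended enolate is silylated on the ester oxygen (second stage of the Chan-type synthesis); the 3Z geometry with methoxy trans to C2 is expected from the lithium-chelated dienolate, and any β,γ-isomer of 4 would converge on the same diene by α-deprotonation.

**Step 4**
Reactants: 6 homoveratric acid ((3,4-dimethoxyphenyl)acetic acid)
Product: 8 2-(3,4-dimethoxyphenyl)-N-methoxy-N-methylacetamide, via acylimidazole 7 (not isolated)
Conditions: CDI, CH2Cl2, 20 °C; then MeNHOMe·HCl, 20 °C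
Reagents that add atoms: N,O-dimethylhydroxylamine hydrochloride, CNOC.Cl
Why: Carbonyldiimidazole activates the acid as the acylimidazole, which is intercepted by the hydroxylamine (Weinreb amide formation) without touching the electron-rich ring.

**Step 5**
Reactants: 8 2-(3,4-dimethoxyphenyl)-N-methoxy-N-methylacetamide; 9 ethynylmagnesium bromide
Product: 10 1-(3,4-dimethoxyphenyl)but-3-yn-2-one
Conditions: 9 (0.5 M in THF, 2 equiv), THF, −20 → 0 °C; inverse quench into cold 1 M HCl; used promptly
Reagents that add atoms: none
Why: The magnesium chelate of the tetrahedral adduct prevents over-addition (Weinreb ketone synthesis), and quenching into acid keeps the released hydroxylamine protonated so that it cannot add to the terminal ynone.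

**Step 6**
Reactants: 5 (3Z)-1,4-dimethoxy-2-(3-methylbut-2-en-1-yl)-1,3-bis(trimethylsilyloxy)buta-1,3-diene; 10 1-(3,4-dimethoxyphenyl)but-3-yn-2-one
Product: 12 1-[2,4-dihydroxy-5-methoxy-3-(3-methylbut-2-en-1-yl)phenyl]-2-(3,4-dimethoxyphenyl)ethanone, via cyclohexa-1,4-diene cycloadduct 11 (not isolated)
Conditions: 5 (1.5 equiv), PhMe, −20 → 20 °C; then 1 M HCl, THF, 0 °C
Reagents that add atoms: none
Why: The electron-rich ketene-acetal diene 5 and the activated terminal ynone 10 should combine in a normal-demand Diels–Alder reaction in which C4 of 5 (future C6, the most nucleophilic terminus because the two oxygens on C1 and the one on C3 all donate towards it) bonds to the alkyne β-carbon (future C5) ahead of the bond between the ketene-acetal carbon (future C8a) and the α-carbon (future C4a); a stepwise Mukaiyama–Michael addition followed by closure of the allenolate onto the oxygen-stabilised allyl cation would lead to the same cyclohexa-1,4-diene 11. The closest known reaction type is the cycloaddition–aromatisation of 1-alkoxy-1,3-bis(silyloxy)butadienes and related 1,1-dialkoxy-3-silyloxybutadienes with acetylenic esters and ketones, which gives 4-acylresorcinol derivatives. Ring A is closed as a six-membered carbocycle in [4+2] mode, both new bonds being intermolecular. On acid work-up both silyl ethers are cleaved, the C8a hemiketal expels methanol to a cyclohexadienone and the C6 hydrogen shifts to oxygen, so C6 keeps its methoxy group while C8a and C7 end as hydroxyls. No stereocentre is created in the product, since the two sp3 centres of 11 are erased on aromatisation. The step needs regioselectivity (acyl on C4a, hydrogen on C5) and chemoselectivity for the alkyne; the first follows from the polarity match described, the second from the inertness of the ketone carbonyl, the trisubstituted prenyl alkene and the veratryl ring towards the diene in the absence of a Lewis acid.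

**Step 7**
Reactants: 12 1-[2,4-dihydroxy-5-methoxy-3-(3-methylbut-2-en-1-yl)phenyl]-2-(3,4-dimethoxyphenyl)ethanone
Product: 14 3-(3,4-dimethoxyphenyl)-7-hydroxy-6-methoxy-8-(3-methylbut-2-en-1-yl)-4H-chromen-4-one, via enaminone 13 (not isolated)
Conditions: Me2NCH(OMe)2 (2 equiv), THF, 65 °C; dilute HCl work-up
Reagents that add atoms: N,N-dimethylformamide dimethyl acetal, COC(OC)N(C)C
Why: The formamide acetal condenses at the benzylic methylene activated by ketone and aryl ring to give the enaminone, and the chelated C8a hydroxyl, the only one that can reach, closes the pyranone by 6-endo addition–elimination with loss of dimethylamine (standard isoflavone synthesis from 2-hydroxydeoxybenzoins).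

**Compound list**

1 | methyl 4-methoxy-3-oxobutanoate (methyl 4-methoxyacetoacetate) | COCC(=O)CC(=O)OC | starting material
2 | 1-bromo-3-methylbut-2-ene (prenyl bromide) | CC(C)=CCBr | starting material
3 | methyl 4-methoxy-2-(3-methylbut-2-en-1-yl)-3-oxobutanoate (racemic, labile C2) | COCC(=O)C(CC=C(C)C)C(=O)OC | intermediate
4 | methyl 4-methoxy-2-(3-methylbut-2-en-1-yl)-3-(trimethylsilyloxy)but-2-enoate (E/Z mixture, geometry erased in step 3) | COCC(O[Si](C)(C)C)=C(CC=C(C)C)C(=O)OC | intermediate
5 | (3Z)-1,4-dimethoxy-2-(3-methylbut-2-en-1-yl)-1,3-bis(trimethylsilyloxy)buta-1,3-diene (C1=C2 geometry not defined, without consequence) | CO/C=C(O[Si](C)(C)C)/C(CC=C(C)C)=C(OC)O[Si](C)(C)C | intermediate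
6 | (3,4-dimethoxyphenyl)acetic acid (homoveratric acid) | COc1ccc(CC(=O)O)cc1OC | starting material
7 | 2-(3,4-dimethoxyphenyl)-1-(1H-imidazol-1-yl)ethanone | COc1ccc(CC(=O)n2ccnc2)cc1OC | intermediate (not isolated)
8 | 2-(3,4-dimethoxyphenyl)-N-methoxy-N-methylacetamide | COc1ccc(CC(=O)N(C)OC)cc1OC | intermediate
9 | ethynylmagnesium bromide | C#C[Mg]Br | starting material
10 | 1-(3,4-dimethoxyphenyl)but-3-yn-2-one | C#CC(=O)Cc1ccc(OC)c(OC)c1 | intermediate
11 | 1-[3,6-dimethoxy-5-(3-methylbut-2-en-1-yl)-4,6-bis(trimethylsilyloxy)cyclohexa-1,4-dien-1-yl]-2-(3,4-dimethoxyphenyl)ethanone (mixture of stereoisomers, both centres lost on aromatisation) | COC1C=C(C(=O)Cc2ccc(OC)c(OC)c2)C(OC)(O[Si](C)(C)C)C(CC=C(C)C)=C1O[Si](C)(C)C | intermediate (not isolated)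
12 | 1-[2,4-dihydroxy-5-methoxy-3-(3-methylbut-2-en-1-yl)phenyl]-2-(3,4-dimethoxyphenyl)ethanone | COc1ccc(CC(=O)c2cc(OC)c(O)c(CC=C(C)C)c2O)cc1OC | intermediate
13 | 3-(dimethylamino)-1-[2,4-dihydroxy-5-methoxy-3-(3-methylbut-2-en-1-yl)phenyl]-2-(3,4-dimethoxyphenyl)prop-2-en-1-one (push–pull alkene, geometry not defined) | COc1ccc(C(=CN(C)C)C(=O)c2cc(OC)c(O)c(CC=C(C)C)c2O)cc1OC | intermediate (not isolated)
14 | 3-(3,4-dimethoxyphenyl)-7-hydroxy-6-methoxy-8-(3-methylbut-2-en-1-yl)-4H-chromen-4-one (achiral) | COc1ccc(-c2coc3c(CC=C(C)C)c(O)c(OC)cc3c2=O)cc1OC | target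

**Step count**

Total: 7 steps. Longest linear sequence: 5 steps (1, 2, 3, 6, 7); the ynone branch (4, 5) joins at step 6.

**Steps most likely to fail**

Step 6. The diene terminus may add to the ynone in a conjugate sense without the second bond closing, so that open-chain material results after work-up. The moisture-sensitive diene may also be lost by protodesilylation before it reacts, a 3E diene isomer may fail to reach the s-cis geometry, or the C8a ketal may collapse with loss of silanol so that C8a ends as a methyl ether. The fallback gives up the de novo ring and sets out from homoveratric acid 6 and prenyl bromide 2. Friedel–Crafts acylation of purchased 4-methoxybenzene-1,3-diol F1 with 6 (BF3·OEt2, 80 °C) should take place para to one hydroxyl and ortho to the other and give 1-(2,4-dihydroxy-5-methoxyphenyl)-2-(3,4-dimethoxyphenyl)ethanone F2. C-prenylation of its phenoxide with 2 (aqueous KOH, 20 °C) can only occur at the carbon between the two hydroxyls, because the other activated position carries the methoxy group. This route comes back at 12.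

Step 5. The liberated N,O-dimethylhydroxylamine may add to the new ynone during the quench, the Grignard reagent may enolise the amide at the benzylic methylene, or the terminal ynone may oligomerise on concentration. The fallback sets out from Weinreb amide 8 and changes the oxidation level. Reduction with DIBAL-H (THF, −78 °C) should give 2-(3,4-dimethoxyphenyl)acetaldehyde F3, and addition of ethynylmagnesium bromide 9 at −78 °C should give racemic 1-(3,4-dimethoxyphenyl)but-3-yn-2-ol F4. Oxidation with Dess–Martin periodinane (CH2Cl2, NaHCO3, 0 °C) then forms the ynone under neutral, amine-free conditions and returns to the route at 10, which would be carried forward as a solution.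

Step 7. The formamide acetal may O-methylate the acidic C7 hydroxyl, or the sequence may stall at the enaminone stage. The fallback sets out from 12 and masks that hydroxyl. Silylation of the non-chelated hydroxyl (TBSCl, imidazole, DMF, 20 °C; the hydrogen-bonded C8a hydroxyl is left free) should give 1-[4-(tert-butyldimethylsilyloxy)-2-hydroxy-5-methoxy-3-(3-methylbut-2-en-1-yl)phenyl]-2-(3,4-dimethoxyphenyl)ethanone F5. Treatment with the formamide acetal as in step 7 should close the pyranone to 7-(tert-butyldimethylsilyloxy)-3-(3,4-dimethoxyphenyl)-6-methoxy-8-(3-methylbut-2-en-1-yl)-4H-chromen-4-one F6, and TBAF (THF, 0 °C) releases the phenol, which rejoins the route at 14.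

**Further compounds**

F1 | step 6 | 4-methoxybenzene-1,3-diol (purchased) | COc1ccc(O)cc1O
F2 | step 6 | 1-(2,4-dihydroxy-5-methoxyphenyl)-2-(3,4-dimethoxyphenyl)ethanone | COc1ccc(CC(=O)c2cc(OC)c(O)cc2O)cc1OC
F3 | step 5 | 2-(3,4-dimethoxyphenyl)acetaldehyde | COc1ccc(CC=O)cc1OC
F4 | step 5 | 1-(3,4-dimethoxyphenyl)but-3-yn-2-ol (racemic) | C#CC(O)Cc1ccc(OC)c(OC)c1
F5 | step 7 | 1-[4-(tert-butyldimethylsilyloxy)-2-hydroxy-5-methoxy-3-(3-methylbut-2-en-1-yl)phenyl]-2-(3,4-dimethoxyphenyl)ethanone | COc1ccc(CC(=O)c2cc(OC)c(O[Si](C)(C)C(C)(C)C)c(CC=C(C)C)c2O)cc1OC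
F6 | step 7 | 7-(tert-butyldimethylsilyloxy)-3-(3,4-dimethoxyphenyl)-6-methoxy-8-(3-methylbut-2-en-1-yl)-4H-chromen-4-one | COc1ccc(-c2coc3c(CC=C(C)C)c(O[Si](C)(C)C(C)(C)C)c(OC)cc3c2=O)cc1OC
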